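**Assumption:** 1, 2, 4, 5, 9 and 20 are taken as catalogue items. Ring letters: A = cyclopentene, B = cyclopentane, C = piperidine, D = cycloheptane, E = lactone.

## Retrosynthetic overview
1. Ring E comes last, by oxidative lactonisation of a 1,6-diol. The side-chain-bearing quaternary carbon comes from a bridge spiro-epoxide by light-driven titanocene radical opening and Giese addition to isopropyl vinyl ketone (key bond).
2. The epoxide comes from the bridging ketone. Ring D is closed by alkylating the piperidone enolate with a chloroethyl arm.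
3. Ring C comes from a double Mannich reaction on an acetyl diquinane, ring B from an intramolecular aldol, and ring A from ring-closing metathesis.
4. The acyclic precursor comes from a trans-3,4-disubstituted butyrolactone and a vinyllithium. The lactone comes from the (R)-epichlorohydrin/malonate cyclopropane.
5. Ring order: A, B, C, D, E.

## Route

Step 1
Reactants: 1 (R)-epichlorohydrin; 2 dimethyl malonate
Product: 3 methyl (1S,5R)-2-oxo-3-oxabicyclo[3.1.0]hexane-1-carboxylate
Conditions: NaOMe, MeOH, reflux
Reagents that add atoms: none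
Why: This is the malonate–epichlorohydrin annulation (epoxide opening, epoxide re-formation, 3-exo-tet cyclopropanation, lactonisation), in which the bought stereocentre is inverted once in a stereospecific SN2 step and the cis ring fusion then fixes the second centre.

Step 2
Reactants: 3 methyl (1S,5R)-2-oxo-3-oxabicyclo[3.1.0]hexane-1-carboxylate; 4 allylmagnesium bromide; 5 (E)-1-bromobut-2-ene
Product: 7 methyl (3R,4R)-3-[(E)-but-2-enyl]-4-(but-3-enyl)-2-oxotetrahydrofuran-3-carboxylate, via bromomagnesium enolate 6 (not isolated)
Conditions: CuBr·SMe2 (20 mol %), THF, −45 °C; then 5, DMPU, −45 °C to rt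
Reagents that add atoms: none
Why: Copper-catalysed homoconjugate addition opens the doubly activated cyclopropane at its CH2 without touching the stereocentre, and the malonate-type enolate is then C-alkylated anti to the new butenyl arm.

Step 3
Reactants: 7 methyl (3R,4R)-3-[(E)-but-2-enyl]-4-(but-3-enyl)-2-oxotetrahydrofuran-3-carboxylate
Product: 8 (3R,4R)-3-[(E)-but-2-enyl]-4-(but-3-enyl)dihydrofuran-2(3H)-one
Conditions: LiCl, H2O, DMSO, 150 °C
Reagents that add atoms: none
Why: In this Krapcho dealkoxycarbonylation the lactone enolate is protonated to the thermodynamic trans-3,4 isomer, which is the relative configuration the target needs at these two carbons.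

Step 4
Reactants: 9 3-bromobut-3-en-1-ol
Product: 10 2-bromo-4-chlorobut-1-ene
Conditions: PPh3, CCl4, CH2Cl2, 0 °C to rt
Reagents that add atoms: carbon tetrachloride ClC(Cl)(Cl)Cl
Why: The Appel reaction converts the primary alcohol into the chloride and leaves the vinyl bromide untouched.

Step 5
Reactants: 8 (3R,4R)-3-[(E)-but-2-enyl]-4-(but-3-enyl)dihydrofuran-2(3H)-one; 10 2-bromo-4-chlorobut-1-ene
Product: 12 (4R,5R)-4-[(E)-but-2-enyl]-2-(2-chloroethyl)-5-(hydroxymethyl)nona-1,8-dien-3-one, via vinyllithium 11 (not isolated)
Conditions: 10, t-BuLi (2 equiv), Et2O, −78 °C; then 8, −78 °C; H2O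
Reagents that add atoms: none
Why: Bromine–lithium exchange followed by 1,2-addition to the lactone stops at the cold tetrahedral lactolate, so one vinyl group is delivered, the alkyl chloride survives at −78 °C and both stereocentres are kept.

Step 6
Reactants: 12 (4R,5R)-4-[(E)-but-2-enyl]-2-(2-chloroethyl)-5-(hydroxymethyl)nona-1,8-dien-3-one
Product: 13 (4R,5R)-4-[(E)-but-2-enyl]-2-(2-chloroethyl)-5-(hydroxymethyl)non-1-ene-3,8-dione
Conditions: PdCl2 (10 mol %), CuCl, O2 (1 atm), DMF/H2O 7:1, rt
Reagents that add atoms: water O
Why: Tsuji–Wacker oxidation takes the only unhindered terminal alkene to the methyl ketone, while the internal crotyl alkene and the electron-poor enone methylene react far more slowly.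

Step 7
Reactants: 13 (4R,5R)-4-[(E)-but-2-enyl]-2-(2-chloroethyl)-5-(hydroxymethyl)non-1-ene-3,8-dione
Product: 14 (5R)-2-(2-chloroethyl)-5-[(2R)-1-hydroxy-5-oxohexan-2-yl]cyclopent-2-en-1-one
Conditions: second-generation Hoveyda–Grubbs catalyst (5 mol %), toluene, 60 °C
Reagents that add atoms: none
Why: Ring-closing metathesis of the crotyl alkene with the enone methylene closes ring A as a 2-substituted cyclopentenone under neutral conditions that do not epimerise the α′ centre.

Step 8
Reactants: 14 (5R)-2-(2-chloroethyl)-5-[(2R)-1-hydroxy-5-oxohexan-2-yl]cyclopent-2-en-1-one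
Product: 15 (1R,3R,3aR,6aS)-1-acetyl-6-(2-chloroethyl)-3-(hydroxymethyl)-1,2,3,3a,4,6a-hexahydropentalen-6a-ol
Conditions: TiCl4, Bu3N, CH2Cl2, −78 °C; aq NH4Cl
Reagents that add atoms: none
Why: In this titanium-mediated soft-enolisation intramolecular aldol addition (five-membered ring only) the tether reaches the enone carbonyl from the face of the side chain, so rings A and B are cis-fused with the new OH cis to the ring-fusion H, the cold titanium aldolate blocks reversal and dehydration, and the acetyl-bearing centre is erased in step 9.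

Step 9
Reactants: 15 (1R,3R,3aR,6aS)-1-acetyl-6-(2-chloroethyl)-3-(hydroxymethyl)-1,2,3,3a,4,6a-hexahydropentalen-6a-ol
Product: 16 (1R,3R,3aR,6aR)-6-(2-chloroethyl)-6a-hydroxy-3-(hydroxymethyl)-1'-methyl-3,3a,4,6a-tetrahydro-2H-spiro[pentalene-1,3'-piperidin]-4'-one
Conditions: MeNH2 (40 % aq), CH2O (37 % aq, 2.2 equiv), AcOH, MeOH, 40 °C
Reagents that add atoms: methylamine CN; formaldehyde C=O
Why: In this double Mannich piperidone annulation across the methyl and methine α-carbons of the acetyl group, the iminium carbon attacks the planar enol from the convex face of the diquinane, so CH2N ends up cis to the OH and the carbonyl carbon sits on the concave face next to the chloroethyl arm.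

Step 10
Reactants: 16 (1R,3R,3aR,6aR)-6-(2-chloroethyl)-6a-hydroxy-3-(hydroxymethyl)-1'-methyl-3,3a,4,6a-tetrahydro-2H-spiro[pentalene-1,3'-piperidin]-4'-one
Product: 18 bridged tetracyclic ketone (rings A to D) as its bis(trimethylsilyl) ether, via bis-silyl ether 17 (not isolated)
Conditions: Me3SiOTf, 2,6-lutidine, CH2Cl2, −78 to 0 °C; solvent swap; KN(SiMe3)2, THF/DMPU, −78 to 40 °C
Reagents that add atoms: trimethylsilyl trifluoromethanesulfonate C[Si](C)(C)OS(=O)(=O)C(F)(F)F
Why: Silylation blocks retro-aldol cleavage, and the only possible enolate then undergoes intramolecular alkylation by the primary chloride through axial attack, which closes ring D as an azabicyclo[4.3.1]decanone whose bridge geometry dictates the new methine configuration.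

Step 11
Reactants: 18 bridged tetracyclic ketone (rings A to D) as its bis(trimethylsilyl) ether
Product: 19 bridge spiro-epoxide of 18
Conditions: trimethylsulfonium iodide, n-BuLi, THF, 0 °C to rt
Reagents that add atoms: trimethylsulfonium iodide C[S+](C)C.[I-]
Why: In this Corey–Chaykovsky epoxidation the small ylide reaches the hindered, non-enolisable-side bridging carbonyl from the piperidine face, and the epoxide configuration does not matter because the carbon becomes a planar radical in step 12.

Step 12
Reactants: 19 bridge spiro-epoxide of 18; 20 4-methylpent-1-en-3-one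
Product: 22 keto triol (rings A to D with CH2OH and 4-methyl-3-oxopentyl on the bridge carbon), via silylated Giese adduct 21 (not isolated)
Conditions: Cp2TiCl2 (10 mol %), 4CzIPN (2 mol %), Hantzsch ester (1.5 equiv), 2,4,6-collidinium chloride, 20 (5 equiv), THF, 450 nm LED, 25 °C; then 1 M HCl
Reagents that add atoms: none
Why: Proposed new method: excited 4CzIPN is reductively quenched by the Hantzsch ester and reduces Cp2TiCl2 to trivalent Cp2TiCl, which opens the epoxide by inner-sphere electron transfer at the more substituted C–O bond to give a planar tertiary β-titanoxy radical on the one-carbon bridge; this nucleophilic radical adds to the vinyl ketone from the piperidine face, because the other face is roofed by ring B and its CH2OSiMe3 group, which forms the key C–C bond and sets the second of two vicinal quaternary carbons with CH2O turned toward ring B; the α-keto radical is then reduced and protonated and tetravalent titanium is released by protonolysis; the closest known reaction type is titanocene-mediated reductive epoxide opening with conjugate addition (Nugent–RajanBabu type) and its dual photoredox variants on simple 2,2-disubstituted epoxides with acrylates, and it has not been shown on a bridge spiro-epoxide flanked by a quaternary carbon, with an alkyl vinyl ketone, or in the presence of an ammonium centre.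

Step 13
Reactants: 22 keto triol (rings A to D with CH2OH and 4-methyl-3-oxopentyl on the bridge carbon)
Product: 25 target CNP0242289.1, via hydroxy aldehyde 23 (not isolated), via lactol 24 (not isolated)
Conditions: Cu(MeCN)4OTf (10 mol %), 2,2'-bipyridine, TEMPO, N-methylimidazole, air, MeCN, rt
Reagents that add atoms: none
Why: Copper/nitroxyl aerobic oxidative lactonisation oxidises the less hindered primary alcohol (on the ring B methine) before the neopentyl one, the aldehyde is captured as a lactol by the nearby neopentyl CH2OH and oxidised on to ring E, and only the required epimer next to the carbonyl can lactolise, so that centre is self-correcting.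

## Compound list
1 | (R)-epichlorohydrin | ClC[C@H]1CO1 | starting material
2 | dimethyl malonate | COC(=O)CC(=O)OC | starting material
3 | methyl (1S,5R)-2-oxo-3-oxabicyclo[3.1.0]hexane-1-carboxylate | COC(=O)[C@]12C[C@H]1COC2=O | intermediate
4 | allylmagnesium bromide | C=CC[Mg]Br | starting material
5 | (E)-1-bromobut-2-ene (crotyl bromide) | C/C=C/CBr | starting material
6 | bromomagnesium enolate of methyl (4R)-4-(but-3-enyl)-2-oxotetrahydrofuran-3-carboxylate | C=CCC[C@H]1COC(=O)C1=C(OC)O[Mg]Br | intermediate
7 | methyl (3R,4R)-3-[(E)-but-2-enyl]-4-(but-3-enyl)-2-oxotetrahydrofuran-3-carboxylate (crotyl trans to butenyl) | O=C1OC[C@H](CCC=C)[C@@]1(C(=O)OC)C/C=C/C | intermediate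
8 | (3R,4R)-3-[(E)-but-2-enyl]-4-(but-3-enyl)dihydrofuran-2(3H)-one (trans) | O=C1OC[C@H](CCC=C)[C@H]1C/C=C/C | intermediate
9 | 3-bromobut-3-en-1-ol | C=C(Br)CCO | starting material
10 | 2-bromo-4-chlorobut-1-ene | C=C(Br)CCCl | intermediate
11 | (4-chlorobut-1-en-2-yl)lithium | [Li]C(=C)CCCl | intermediate
12 | (4R,5R)-4-[(E)-but-2-enyl]-2-(2-chloroethyl)-5-(hydroxymethyl)nona-1,8-dien-3-one (in equilibrium with its lactol) | C=C(CCCl)C(=O)[C@H](C/C=C/C)[C@H](CO)CCC=C | intermediate
13 | (4R,5R)-4-[(E)-but-2-enyl]-2-(2-chloroethyl)-5-(hydroxymethyl)non-1-ene-3,8-dione | C=C(CCCl)C(=O)[C@H](C/C=C/C)[C@H](CO)CCC(C)=O | intermediate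
14 | (5R)-2-(2-chloroethyl)-5-[(2R)-1-hydroxy-5-oxohexan-2-yl]cyclopent-2-en-1-one | O=C1C(CCCl)=CC[C@@H]1[C@H](CO)CCC(C)=O | intermediate
15 | cis-fused diquinane aldol; OH, ring-fusion H and acetyl on the convex face, CH2OH on the concave face | CC(=O)[C@@H]1C[C@@H](CO)[C@H]2CC=C(CCCl)[C@@]12O | intermediate
16 | spiro-piperidone (rings A, B, C); CH2N cis to OH, carbonyl carbon cis to the chloroethyl-bearing alkene carbon | CN1CCC(=O)[C@@]2(C1)C[C@@H](CO)[C@H]3CC=C(CCCl)[C@@]23O | intermediate
17 | bis(trimethylsilyl) ether of 16 | CN1CCC(=O)[C@@]2(C1)C[C@@H](CO[Si](C)(C)C)[C@H]3CC=C(CCCl)[C@@]23O[Si](C)(C)C | intermediate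
18 | bridged tetracyclic ketone (8-methyl-8-azabicyclo[4.3.1]decan-10-one core fused to rings A and B), bis(trimethylsilyl) ether | O=C1[C@H]2CN(C)C[C@@]13C[C@@H](CO[Si](C)(C)C)[C@H]4CC=C(CC2)[C@@]34O[Si](C)(C)C | intermediate
19 | bridge spiro-epoxide of 18 (epoxide CH2 on the piperidine side) | C1O[C@@]12[C@H]3CN(C)C[C@@]24C[C@@H](CO[Si](C)(C)C)[C@H]5CC=C(CC3)[C@@]45O[Si](C)(C)C | intermediate
20 | 4-methylpent-1-en-3-one (isopropyl vinyl ketone) | C=CC(=O)C(C)C | starting material
21 | Giese adduct, bis(trimethylsilyl) ether; side chain over the piperidine, CH2OH over ring D | CC(C)C(=O)CC[C@@]1(CO)[C@H]2CN(C)C[C@@]13C[C@@H](CO[Si](C)(C)C)[C@H]4CC=C(CC2)[C@@]34O[Si](C)(C)C | intermediate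
22 | keto triol | CC(C)C(=O)CC[C@@]1(CO)[C@H]2CN(C)C[C@@]13C[C@@H](CO)[C@H]4CC=C(CC2)[C@@]34O | intermediate
23 | hydroxy aldehyde | CC(C)C(=O)CC[C@@]1(CO)[C@H]2CN(C)C[C@@]13C[C@@H](C=O)[C@H]4CC=C(CC2)[C@@]34O | intermediate
24 | seven-membered lactol | CC(C)C(=O)CC[C@]12COC(O)[C@@H]3C[C@]14CN(C)C[C@H]2CCC1=CC[C@H]3[C@@]14O | intermediate
25 | CNP0242289.1 | CC(C)C(=O)CC[C@]12COC(=O)[C@@H]3C[C@]14CN(C)C[C@H]2CCC1=CC[C@H]3[C@@]14O | target

## Step count and risks
Total steps: 13. Longest linear sequence: 12 (steps 1 to 3 and 5 to 13).

**Step 12 (the new step).**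
- Risks: slow opening of the very hindered epoxide, transannular attack of the radical on the ring A alkene, simple reduction of the radical, and oxidation of the amine by the photocatalyst.
- Fallback (known chemistry only): it sets out from 18 and comes back at 22. Wittig methoxymethylenation of 18 (MeOCH2PPh3Cl, KOtBu) gives the methyl enol ether F1. Treatment with 1 M HCl in THF hydrolyses the enol ether and both silyl ethers to the bridge aldehyde F2. Its enolate (catalytic KOH in MeOH/THF) adds in a Michael reaction to 20 from the piperidine face and gives the quaternary keto aldehyde F3. NaBH(OAc)3 then reduces only the aldehyde and delivers 22.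

**Step 9.**
- Risks: the aldol 15 can dehydrate under acid before its α-carbon is quaternised, and that carbon is neopentyl-like.
- Fallback: it sets out from 15 and comes back at 16, and it uses the dehydration on purpose. Catalytic p-TsOH in toluene gives the acetyl diene F4. N-methylnitrone (MeNHOH·HCl, paraformaldehyde, NaOAc, toluene, 110 °C) adds across the acetyl-bearing double bond from the convex face, carbon to the α-carbon and oxygen to the β-carbon, and gives the isoxazolidine F5. This adduct holds CH2N and O cis by construction. Zn/AcOH cleaves the N–O bond to the amino diol F6. Aqueous CH2O/AcOH then closes the piperidone by a single intramolecular Mannich reaction to give 16.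

**Step 10.**
- Risks: closing a seven-membered bridged ring with a chloride may lose out to elimination of HCl.

## Further compounds
F1 | step 12 | methyl enol ether of 18 | COC=C1[C@H]2CN(C)C[C@@]13C[C@@H](CO[Si](C)(C)C)[C@H]4CC=C(CC2)[C@@]34O[Si](C)(C)C
F2 | step 12 | bridge aldehyde diol (epimers at the formyl carbon) | O=CC1[C@H]2CN(C)C[C@@]13C[C@@H](CO)[C@H]4CC=C(CC2)[C@@]34O
F3 | step 12 | quaternary keto aldehyde | CC(C)C(=O)CC[C@@]1(C=O)[C@H]2CN(C)C[C@@]13C[C@@H](CO)[C@H]4CC=C(CC2)[C@@]34O
F4 | step 9 | acetyl diene | CC(=O)C1=C2C(CCCl)=CC[C@@H]2[C@H](CO)C1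
F5 | step 9 | isoxazolidine | CC(=O)[C@]12CN(C)O[C@@]1(C(CCCl)=CC3)[C@H]3[C@H](CO)C2
F6 | step 9 | amino diol | CC(=O)[C@@]1(CNC)C[C@@H](CO)[C@H]2CC=C(CCCl)[C@@]12O
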